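**Plan**

1. Retrosynthesis: (i) the epoxide C–O bonds are cut back to the 13E allylic alcohol; (ii) C8=C17 is cut back to a C8 ketone and a C1=C2 double bond is added; (iii) C5–C10 and C3–C4 are cut together (intramolecular Diels–Alder); (iv) the (Z)-diene is traced to an unsaturated δ-lactone; (v) C8–C9 is cut by an allylboration.
2. Enabling feature: in ring A the carbonyl-bearing quaternary C4 and C5–H lie next to the methyl-bearing quaternary C10, with C1–C3 unsubstituted. Ring A is therefore the adduct of a C4=C5 enal and a C10=C1–C2=C3 diene, and C6–C9 of ring B is the four-carbon tether.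
3. Forward: a geraniol-derived allylboronate (C9–C16, C20) and a C6 enoate aldehyde (C4–C8, C18, C19) are joined at C8–C9. Acrylate ring-closing metathesis gives a lactone that fixes the Z diene geometry; reduction and Wittig olefination open it to the dienyl keto-enal. One cycloaddition then closes rings A and B.
4. Helpers and their removal: the lactone (temporary ring), the C19 aldehyde (activation, returned to the methyl ester), the C8 ketone (planar tether atom, later the methylene) and the C1=C2 bond (hydrogenated).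
5. Stereochemistry: C9 comes from the chiral phosphoric acid in the allylboration. C4, C5 and C10 come from the cycloaddition (E enal, Z diene, allylic strain at C9). C13 and C14 come from D-(−)-tartrate in the Sharpless epoxidation, and 13E from geraniol.

Key step: step 12

Remark: as written, the SMILES has H-5 and CH3-20 on the same face (cis-fused decalin, 4S,5S,9S,10R,13R,14R); the route is built for this isomer. Atom numbers C1–C20 are labdane numbers (ring A: C1–C5, C10; ring B: C5–C10; side chain C11–C16; C17 on C8; C18/C19 on C4; C20 on C10).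

**Route**

Step 1
Reactants: 1 geraniol; 2 tert-butyl(chloro)diphenylsilane
Product: 3 tert-butyl{[(2E)-3,7-dimethylocta-2,6-dien-1-yl]oxy}diphenylsilane
Conditions: imidazole, DMF, rt
Reagents that add atoms: 2 tert-butyl(chloro)diphenylsilane, CC(C)(C)[Si](Cl)(c1ccccc1)c1ccccc1
Why: Standard silylation of a primary allylic alcohol gives a robust ether that should carry O15 through all later steps.

Step 2
Reactants: 3 geranyl silyl ether; 4 tert-butyl hydroperoxide
Product: 5 (2E,6E)-8-{[tert-butyl(diphenyl)silyl]oxy}-2,6-dimethylocta-2,6-dien-1-ol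
Conditions: SeO2 (cat.), t-BuOOH, salicylic acid (cat.), CH2Cl2, rt
Reagents that add atoms: 4 tert-butyl hydroperoxide, CC(C)(C)OO
Why: Sharpless–Umbreit allylic oxidation (ene reaction, then 2,3-sigmatropic shift) should oxidise the E methyl group of the distal, more electron-rich trisubstituted alkene, as is established for geranyl esters and ethers.

Step 3
Reactants: 5 allylic alcohol; 6 bis(pinacolato)diboron
Product: 7 tert-butyl{[(2E,6E)-3,7-dimethyl-8-(4,4,5,5-tetramethyl-1,3,2-dioxaborolan-2-yl)octa-2,6-dien-1-yl]oxy}diphenylsilane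
Conditions: [Pd(MeCN)4](BF4)2 (5 mol %), B2pin2, DMSO/MeOH, 40 °C
Reagents that add atoms: 6 bis(pinacolato)diboron, CC1(C)OB(OC1(C)C)B1OC(C)(C)C(C)(C)O1
Why: Palladium-catalysed borylation of an allylic alcohol through an η3-allylpalladium intermediate should place boron on the unsubstituted terminus and keep the E geometry, while the allylic silyl ether at the other end does not ionise.

Step 4
Reactants: 8 2,3-dihydrofuran; 9 methyl 2-(triphenyl-λ5-phosphanylidene)propanoate
Product: 11 methyl (2E)-6-hydroxy-2-methylhex-2-enoate, via tetrahydrofuran-2-ol 10 (not isolated)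
Conditions: 0.2 M aq. HCl, 0 °C → rt; NaHCO3; then 9, CH2Cl2, rt
Reagents that add atoms: 9 methyl 2-(triphenyl-λ5-phosphanylidene)propanoate, COC(=O)C(C)=P(c1ccccc1)(c1ccccc1)c1ccccc1
Why: Acid hydration of the enol ether gives the lactol, whose open hydroxy-aldehyde form should undergo Wittig olefination with the stabilised ylide to the E trisubstituted enoate.

Step 5
Reactants: 11 methyl (2E)-6-hydroxy-2-methylhex-2-enoate
Product: 12 methyl (2E)-2-methyl-6-oxohex-2-enoate
Conditions: TEMPO (cat.), PhI(OAc)2, CH2Cl2, rt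
Reagents that add atoms: none
Why: Oxoammonium (TEMPO) oxidation of a primary alcohol stops at the aldehyde and leaves the enoate untouched.

Step 6
Reactants: 7 allylboronate; 12 aldehyde
Product: 13 methyl (2E,6S,7R,10E)-12-{[tert-butyl(diphenyl)silyl]oxy}-6-hydroxy-2,10-dimethyl-7-(prop-1-en-2-yl)dodeca-2,10-dienoate
Conditions: (R)-TRIP [(R)-3,3'-bis(2,4,6-triisopropylphenyl)-1,1'-binaphthyl-2,2'-diyl hydrogen phosphate] (5 mol %), 4 Å molecular sieves, toluene, −30 °C; aqueous work-up
Reagents that add atoms: none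
Why: Chiral-phosphoric-acid-catalysed allylboration through a chair (Zimmerman–Traxler) transition state should give the anti product from the E γ-substituent, and the (R)-catalyst, which directs allyl transfer to the Re face of aldehydes, should set C9 (7R here, with 6S at the carbinol) while bond formation at the γ-carbon creates the isopropenyl group.

Step 7
Reactants: 13 homoallylic alcohol; 14 acryloyl chloride
Product: 15 methyl (2E,6S,7R,10E)-6-(acryloyloxy)-12-{[tert-butyl(diphenyl)silyl]oxy}-2,10-dimethyl-7-(prop-1-en-2-yl)dodeca-2,10-dienoate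
Conditions: CH2=CHCOCl, Et3N, DMAP (cat.), CH2Cl2, 0 °C
Reagents that add atoms: 14 acryloyl chloride, C=CC(Cl)=O
Why: O-Acylation of the secondary alcohol installs the second alkene for ring closure without touching a stereocentre.

Step 8
Reactants: 15 acrylate
Product: 16 methyl (2E)-5-[(2S,3R)-3-[(3E)-5-{[tert-butyl(diphenyl)silyl]oxy}-3-methylpent-3-en-1-yl]-4-methyl-6-oxo-3,6-dihydro-2H-pyran-2-yl]-2-methylpent-2-enoate
Conditions: second-generation Grubbs catalyst (H2IMes)(PCy3)Cl2Ru=CHPh (5 mol %), toluene, 80 °C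
Reagents that add atoms: none
Why: Ring-closing metathesis of an acrylate with a 1,1-disubstituted alkene to a 4-methyl-5,6-dihydropyran-2-one is a standard closure, the six-membered ring forces the C10=C1 bond to be Z (C9 cis to C2), and the two trisubstituted alkenes should stay spectators.

Step 9
Reactants: 16 lactone
Product: 17 (5R,6S)-5-[(3E)-5-{[tert-butyl(diphenyl)silyl]oxy}-3-methylpent-3-en-1-yl]-6-[(3E)-5-hydroxy-4-methylpent-3-en-1-yl]-4-methyl-5,6-dihydro-2H-pyran-2-ol (mixture of anomers)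
Conditions: i-Bu2AlH (3.5 equiv), CH2Cl2, −78 °C; aq. KNaC4H4O6
Reagents that add atoms: none
Why: At −78 °C diisobutylaluminium hydride reduction should take the lactone only to the lactol (stable aluminium hemiacetal) and the enoate to the allylic alcohol in one operation.

Step 10
Reactants: 17 lactol; 18 methyltriphenylphosphonium bromide
Product: 19 (2E,6S,7R,10E)-12-{[tert-butyl(diphenyl)silyl]oxy}-2,10-dimethyl-7-[(2Z)-penta-2,4-dien-2-yl]dodeca-2,10-diene-1,6-diol
Conditions: Ph3PCH3Br, KN(SiMe3)2 (excess), THF, 0 °C → rt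
Reagents that add atoms: 18 methyltriphenylphosphonium bromide, C[P+](c1ccccc1)(c1ccccc1)c1ccccc1.[Br-]
Why: Wittig methylenation of the ring-opened lactol (a Z hydroxy enal) gives the terminal diene, and the Z geometry of C10=C1 is inherited from the ring because that bond is not touched.

Step 11
Reactants: 19 diene diol
Product: 20 (2E,7R,10E)-12-{[tert-butyl(diphenyl)silyl]oxy}-2,10-dimethyl-6-oxo-7-[(2Z)-penta-2,4-dien-2-yl]dodeca-2,10-dienal
Conditions: Dess–Martin periodinane (2.5 equiv), NaHCO3, CH2Cl2, 0 °C → rt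
Reagents that add atoms: none
Why: Buffered Dess–Martin oxidation converts the allylic alcohol to the E enal and the C8 alcohol to the ketone under neutral conditions that should not enolise the skipped dienyl ketone.

Step 12
Reactants: 20 dienyl keto-enal
Product: 21 (1S,4aS,5R,8aS)-5-[(3E)-5-{[tert-butyl(diphenyl)silyl]oxy}-3-methylpent-3-en-1-yl]-1,4a-dimethyl-6-oxo-1,2,4a,5,6,7,8,8a-octahydronaphthalene-1-carbaldehyde (cis-fused)
Conditions: Me2AlCl (2.2 equiv), CH2Cl2, −78 → −20 °C; aq. NaHCO3/KNaC4H4O6 work-up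
Reagents that add atoms: none
Why: Me2AlCl activates the (E)-enal, whose C4=C5 bond adds across the (Z)-diene C10=C1–C2=C3 in a concerted, asynchronous [4+2] cycloaddition; the closest known reaction type is the Lewis-acid-promoted intramolecular Diels–Alder reaction of 1,7,9-decatrienals, including (Z)-dienes that give cis-fused decalins. Ring A is closed by the cycloaddition itself (new bonds C5–C10 and C3–C4, new C1=C2), and ring B is closed by the C5–C10 bond through the four-carbon tether C6–C9 (type 1 mode, six-membered). C4 is set relative to C5 by suprafacial addition to the E enal (CHO cis to H-5), and C5 relative to C10 by the Z diene: the tether sits on the inside position of C10, so only the tether-exo, CHO-endo approach is geometrically possible and H-5 and CH3-20 should end up cis. C9 is the controlling stereocentre for the face: allylic 1,3-strain against C2/C3 of the s-cis diene should hold H-9 in the diene plane with C8 above and C11 below, so the dienophile adds anti to C11 and C11 ends up cis to CH3-20. The step needs this facial selectivity and no enolisation toward C9 or 1,5-hydrogen shift; the planar C8 carbonyl leaves no axial tether substituent to clash with CH3-20 in the chair-like tether, and Lewis-acid activation allows a temperature at which the C9–H, which lies in the nodal plane of the diene, should stay untouched.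

Step 13
Reactants: 21 cycloadduct aldehyde; 22 sodium chlorite
Product: 23 (1S,4aS,5R,8aS)-5-[(3E)-5-{[tert-butyl(diphenyl)silyl]oxy}-3-methylpent-3-en-1-yl]-1,4a-dimethyl-6-oxo-1,2,4a,5,6,7,8,8a-octahydronaphthalene-1-carboxylic acid
Conditions: NaClO2, NaH2PO4, 2-methylbut-2-ene, t-BuOH/H2O, 0 °C → rt
Reagents that add atoms: 22 sodium chlorite, [Na+].[O-]Cl=O
Why: Pinnick oxidation converts the non-enolisable neopentyl aldehyde to the acid under buffered conditions that should spare the alkenes (hypochlorite is scavenged) and the C9 centre.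

Step 14
Reactants: 23 acid; 24 (trimethylsilyl)diazomethane
Product: 25 methyl (1S,4aS,5R,8aS)-5-[(3E)-5-{[tert-butyl(diphenyl)silyl]oxy}-3-methylpent-3-en-1-yl]-1,4a-dimethyl-6-oxo-1,2,4a,5,6,7,8,8a-octahydronaphthalene-1-carboxylate
Conditions: TMSCHN2, MeOH/toluene, 0 °C
Reagents that add atoms: 24 (trimethylsilyl)diazomethane, C[Si](C)(C)C=[N+]=[N-]
Why: Diazoalkane O-methylation of the hindered acid is neutral, so the epimerisable C9 next to the ketone is not put at risk.

Step 15
Reactants: 25 unsaturated keto ester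
Product: 26 methyl (1S,4aS,5R,8aS)-5-[(3E)-5-{[tert-butyl(diphenyl)silyl]oxy}-3-methylpent-3-en-1-yl]-1,4a-dimethyl-6-oxodecahydronaphthalene-1-carboxylate
Conditions: H2 (1–4 atm), RhCl(PPh3)3 (10 mol %), benzene/EtOH, rt
Reagents that add atoms: none
Why: Homogeneous hydrogenation with Wilkinson's catalyst RhCl(PPh3)3 discriminates by alkene substitution, so the cis-disubstituted ring alkene C1=C2 should be reduced and the trisubstituted side-chain alkene left.

Step 16
Reactants: 26 saturated keto ester; 27 dibromomethane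
Product: 28 methyl (1S,4aR,5S,8aS)-5-[(3E)-5-{[tert-butyl(diphenyl)silyl]oxy}-3-methylpent-3-en-1-yl]-1,4a-dimethyl-6-methylidenedecahydronaphthalene-1-carboxylate
Conditions: Zn, CH2Br2, TiCl4, THF/CH2Cl2, 0 °C → rt
Reagents that add atoms: 27 dibromomethane, BrCBr
Why: Takai–Lombardo methylenation is non-basic, so the ketone should be converted to the exocyclic alkene without epimerisation at C9, and the hindered ester and the silyl ether are tolerated.

Step 17
Reactants: 28 silyl ether
Product: 29 methyl (1S,4aR,5S,8aS)-5-[(3E)-5-hydroxy-3-methylpent-3-en-1-yl]-1,4a-dimethyl-6-methylidenedecahydronaphthalene-1-carboxylate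
Conditions: Bu4NF, THF, 0 °C → rt
Reagents that add atoms: none
Why: Fluoride cleavage of the silyl ether frees the allylic alcohol while the hindered methyl ester stays inert.

Step 18
Reactants: 29 allylic alcohol; 4 tert-butyl hydroperoxide
Product: 30 methyl (1S,4aR,5S,8aS)-5-{2-[(2R,3R)-3-(hydroxymethyl)-2-methyloxiran-2-yl]ethyl}-1,4a-dimethyl-6-methylidenedecahydronaphthalene-1-carboxylate (target, CNP0175926.1)
Conditions: Ti(Oi-Pr)4 (10 mol %), D-(−)-diethyl tartrate (12 mol %), t-BuOOH, 4 Å molecular sieves, CH2Cl2, −20 °C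
Reagents that add atoms: 4 tert-butyl hydroperoxide, CC(C)(C)OO
Why: Sharpless asymmetric epoxidation is selective for the allylic alcohol over the exocyclic alkene, and D-(−)-tartrate should give the (13R,14R)-epoxide (the series enantiomeric to that from geraniol with L-(+)-tartrate), the trans relation following from the E alkene.

**Compound list**

1 | geraniol, (2E)-3,7-dimethylocta-2,6-dien-1-ol | CC(C)=CCC/C(C)=C/CO | starting material
2 | tert-butyl(chloro)diphenylsilane | CC(C)(C)[Si](Cl)(c1ccccc1)c1ccccc1 | starting material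
3 | tert-butyl{[(2E)-3,7-dimethylocta-2,6-dien-1-yl]oxy}diphenylsilane | CC(C)=CCC/C(C)=C/CO[Si](c1ccccc1)(c1ccccc1)C(C)(C)C | intermediate
4 | tert-butyl hydroperoxide | CC(C)(C)OO | starting material
5 | (2E,6E)-8-{[tert-butyl(diphenyl)silyl]oxy}-2,6-dimethylocta-2,6-dien-1-ol | OC/C(C)=C/CC/C(C)=C/CO[Si](c1ccccc1)(c1ccccc1)C(C)(C)C | intermediate
6 | bis(pinacolato)diboron | CC1(C)OB(OC1(C)C)B1OC(C)(C)C(C)(C)O1 | starting material
7 | tert-butyl{[(2E,6E)-3,7-dimethyl-8-(4,4,5,5-tetramethyl-1,3,2-dioxaborolan-2-yl)octa-2,6-dien-1-yl]oxy}diphenylsilane | CC1(C)OB(C/C(C)=C/CC/C(C)=C/CO[Si](c2ccccc2)(c2ccccc2)C(C)(C)C)OC1(C)C | intermediate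
8 | 2,3-dihydrofuran | C1=COCC1 | starting material
9 | methyl 2-(triphenyl-λ5-phosphanylidene)propanoate | COC(=O)C(C)=P(c1ccccc1)(c1ccccc1)c1ccccc1 | starting material
10 | tetrahydrofuran-2-ol | OC1CCCO1 | intermediate (not isolated)
11 | methyl (2E)-6-hydroxy-2-methylhex-2-enoate | COC(=O)/C(C)=C/CCCO | intermediate
12 | methyl (2E)-2-methyl-6-oxohex-2-enoate | COC(=O)/C(C)=C/CCC=O | intermediate
13 | methyl (2E,6S,7R,10E)-12-{[tert-butyl(diphenyl)silyl]oxy}-6-hydroxy-2,10-dimethyl-7-(prop-1-en-2-yl)dodeca-2,10-dienoate | COC(=O)/C(C)=C/CC[C@H](O)[C@H](CC/C(C)=C/CO[Si](c1ccccc1)(c1ccccc1)C(C)(C)C)C(C)=C | intermediate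
14 | acryloyl chloride | C=CC(Cl)=O | starting material
15 | methyl (2E,6S,7R,10E)-6-(acryloyloxy)-12-{[tert-butyl(diphenyl)silyl]oxy}-2,10-dimethyl-7-(prop-1-en-2-yl)dodeca-2,10-dienoate | COC(=O)/C(C)=C/CC[C@H](OC(=O)C=C)[C@H](CC/C(C)=C/CO[Si](c1ccccc1)(c1ccccc1)C(C)(C)C)C(C)=C | intermediate
16 | methyl (2E)-5-[(2S,3R)-3-[(3E)-5-{[tert-butyl(diphenyl)silyl]oxy}-3-methylpent-3-en-1-yl]-4-methyl-6-oxo-3,6-dihydro-2H-pyran-2-yl]-2-methylpent-2-enoate | COC(=O)/C(C)=C/CC[C@@H]1OC(=O)C=C(C)[C@H]1CC/C(C)=C/CO[Si](c1ccccc1)(c1ccccc1)C(C)(C)C | intermediate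
17 | (5R,6S)-5-[(3E)-5-{[tert-butyl(diphenyl)silyl]oxy}-3-methylpent-3-en-1-yl]-6-[(3E)-5-hydroxy-4-methylpent-3-en-1-yl]-4-methyl-5,6-dihydro-2H-pyran-2-ol (anomers) | OC/C(C)=C/CC[C@@H]1OC(O)C=C(C)[C@H]1CC/C(C)=C/CO[Si](c1ccccc1)(c1ccccc1)C(C)(C)C | intermediate
18 | methyltriphenylphosphonium bromide | C[P+](c1ccccc1)(c1ccccc1)c1ccccc1.[Br-] | starting material
19 | (2E,6S,7R,10E)-12-{[tert-butyl(diphenyl)silyl]oxy}-2,10-dimethyl-7-[(2Z)-penta-2,4-dien-2-yl]dodeca-2,10-diene-1,6-diol | OC/C(C)=C/CC[C@H](O)[C@H](CC/C(C)=C/CO[Si](c1ccccc1)(c1ccccc1)C(C)(C)C)/C(C)=C\C=C | intermediate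
20 | (2E,7R,10E)-12-{[tert-butyl(diphenyl)silyl]oxy}-2,10-dimethyl-6-oxo-7-[(2Z)-penta-2,4-dien-2-yl]dodeca-2,10-dienal | O=C/C(C)=C/CCC(=O)[C@H](CC/C(C)=C/CO[Si](c1ccccc1)(c1ccccc1)C(C)(C)C)/C(C)=C\C=C | intermediate
21 | (1S,4aS,5R,8aS)-5-[(3E)-5-{[tert-butyl(diphenyl)silyl]oxy}-3-methylpent-3-en-1-yl]-1,4a-dimethyl-6-oxo-1,2,4a,5,6,7,8,8a-octahydronaphthalene-1-carbaldehyde | O=C1CC[C@H]2[C@](C)(C=CC[C@]2(C)C=O)[C@H]1CC/C(C)=C/CO[Si](c1ccccc1)(c1ccccc1)C(C)(C)C | intermediate
22 | sodium chlorite | [Na+].[O-]Cl=O | starting material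
23 | (1S,4aS,5R,8aS)-5-[(3E)-5-{[tert-butyl(diphenyl)silyl]oxy}-3-methylpent-3-en-1-yl]-1,4a-dimethyl-6-oxo-1,2,4a,5,6,7,8,8a-octahydronaphthalene-1-carboxylic acid | O=C1CC[C@H]2[C@](C)(C=CC[C@]2(C)C(=O)O)[C@H]1CC/C(C)=C/CO[Si](c1ccccc1)(c1ccccc1)C(C)(C)C | intermediate
24 | (trimethylsilyl)diazomethane | C[Si](C)(C)C=[N+]=[N-] | starting material
25 | methyl (1S,4aS,5R,8aS)-5-[(3E)-5-{[tert-butyl(diphenyl)silyl]oxy}-3-methylpent-3-en-1-yl]-1,4a-dimethyl-6-oxo-1,2,4a,5,6,7,8,8a-octahydronaphthalene-1-carboxylate | O=C1CC[C@H]2[C@](C)(C=CC[C@]2(C)C(=O)OC)[C@H]1CC/C(C)=C/CO[Si](c1ccccc1)(c1ccccc1)C(C)(C)C | intermediate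
26 | methyl (1S,4aS,5R,8aS)-5-[(3E)-5-{[tert-butyl(diphenyl)silyl]oxy}-3-methylpent-3-en-1-yl]-1,4a-dimethyl-6-oxodecahydronaphthalene-1-carboxylate | O=C1CC[C@H]2[C@](C)(CCC[C@]2(C)C(=O)OC)[C@H]1CC/C(C)=C/CO[Si](c1ccccc1)(c1ccccc1)C(C)(C)C | intermediate
27 | dibromomethane | BrCBr | starting material
28 | methyl (1S,4aR,5S,8aS)-5-[(3E)-5-{[tert-butyl(diphenyl)silyl]oxy}-3-methylpent-3-en-1-yl]-1,4a-dimethyl-6-methylidenedecahydronaphthalene-1-carboxylate | C=C1CC[C@H]2[C@](C)(CCC[C@]2(C)C(=O)OC)[C@H]1CC/C(C)=C/CO[Si](c1ccccc1)(c1ccccc1)C(C)(C)C | intermediate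
29 | methyl (1S,4aR,5S,8aS)-5-[(3E)-5-hydroxy-3-methylpent-3-en-1-yl]-1,4a-dimethyl-6-methylidenedecahydronaphthalene-1-carboxylate | C=C1CC[C@H]2[C@](C)(CCC[C@]2(C)C(=O)OC)[C@H]1CC/C(C)=C/CO | intermediate
30 | methyl (1S,4aR,5S,8aS)-5-{2-[(2R,3R)-3-(hydroxymethyl)-2-methyloxiran-2-yl]ethyl}-1,4a-dimethyl-6-methylidenedecahydronaphthalene-1-carboxylate | C=C1CC[C@H]2[C@](C)(CCC[C@]2(C)C(=O)OC)[C@H]1CC[C@@]1(C)O[C@@H]1CO | target

**Step count and risks**

Total steps: 18. Longest linear sequence: 16 steps (steps 1–3, then 6–18); steps 4–5 form the short branch.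

Steps most likely to fail:

1. Step 12 (cycloaddition). The Lewis acid may enolise the C8 ketone toward C9, which would erase the only stereocentre or conjugate the diene. The crowded s-cis (Z)-diene may also react so slowly that side reactions win. The fallback sets out from 19 and comes back at 25; it runs the cycloaddition at the alcohol oxidation level with an equatorial C8 ester.
   From 19, MnO2 (CH2Cl2) oxidises only the allylic alcohol to (2E,6S,7R,10E)-12-{[tert-butyl(diphenyl)silyl]oxy}-6-hydroxy-2,10-dimethyl-7-[(2Z)-penta-2,4-dien-2-yl]dodeca-2,10-dienal F1. Mitsunobu esterification (4-nitrobenzoic acid, PPh3, DIAD) inverts C8 and should give the (6R)-4-nitrobenzoate of that hydroxy enal F2. Its C8 oxygen is then trans to C11 on the future ring B, hence equatorial in the chair-like tether, and C9 is no longer α to a carbonyl. Cycloaddition (Me2AlCl, CH2Cl2, or toluene at 110 °C) under the same geometric control should give the 4-nitrobenzoate of the 6-hydroxy octahydronaphthalene-1-carbaldehyde F3. NaClO2 oxidation gives the corresponding carboxylic acid F4, and TMSCHN2 gives its methyl ester F5. K2CO3 in MeOH removes the nitrobenzoate to give the 6-hydroxy methyl ester F6. Dess–Martin oxidation of the C8 alcohol returns to 25.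

2. Step 15 (hydrogenation). The trisubstituted C13=C14 alkene may be over-reduced, or the ring alkene next to the quaternary C10 may react too slowly. The fallback sets out from 25 and comes back at 30; it stores the side-chain alkene as the target's own epoxide before hydrogenation.
   From 25, Bu4NF gives the 6-oxo octahydronaphthalene allylic alcohol F7. Sharpless epoxidation (Ti(Oi-Pr)4, D-(−)-diethyl tartrate, t-BuOOH) gives the corresponding (2R,3R)-epoxy alcohol F8. H2 over Pd on carbon (EtOAc) then saturates the only remaining alkene to give the 6-oxo decahydronaphthalene epoxy alcohol F9; a trisubstituted epoxide should not be hydrogenolysed under these conditions. Methylenation with excess Ph3P=CH2 (THF, 0 °C) gives 30; the primary alkoxide is carried along, and Payne equilibration favours the trisubstituted epoxide.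

3. Step 6 (allylboration). The catalyst may give poor enantiofacial control with the γ,β-disubstituted allylboronate and an aliphatic aldehyde. The fallback sets out from 7 and 12 and comes back at 13; it replaces catalyst control by kinetic resolution.
   Uncatalysed allylboration (toluene, rt) passes through the same chair transition state and should give the racemic anti alcohol, that is 13 together with its enantiomer, methyl (2E,6R,7S,10E)-12-{[tert-butyl(diphenyl)silyl]oxy}-6-hydroxy-2,10-dimethyl-7-(prop-1-en-2-yl)dodeca-2,10-dienoate F10. Lipase-catalysed transesterification (Burkholderia cepacia lipase, vinyl acetate, hexane) should acylate the (6R)-enantiomer, the branched C7 side being the large group in the Kazlauskas rule, to give the (6R,7S)-acetate F11. Unreacted (6S,7R)-13 is separated by chromatography and continues at step 7.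

**Further compounds**

F1 | step 12 | (2E,6S,7R,10E)-12-{[tert-butyl(diphenyl)silyl]oxy}-6-hydroxy-2,10-dimethyl-7-[(2Z)-penta-2,4-dien-2-yl]dodeca-2,10-dienal | O=C/C(C)=C/CC[C@H](O)[C@H](CC/C(C)=C/CO[Si](c1ccccc1)(c1ccccc1)C(C)(C)C)/C(C)=C\C=C
F2 | step 12 | (2E,6R,7R,10E)-12-{[tert-butyl(diphenyl)silyl]oxy}-2,10-dimethyl-1-oxo-7-[(2Z)-penta-2,4-dien-2-yl]dodeca-2,10-dien-6-yl 4-nitrobenzoate | O=C/C(C)=C/CC[C@@H](OC(=O)c1ccc(cc1)[N+](=O)[O-])[C@H](CC/C(C)=C/CO[Si](c1ccccc1)(c1ccccc1)C(C)(C)C)/C(C)=C\C=C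
F3 | step 12 | 4-nitrobenzoate of (1S,4aS,5R,6R,8aS)-5-[(3E)-5-{[tert-butyl(diphenyl)silyl]oxy}-3-methylpent-3-en-1-yl]-6-hydroxy-1,4a-dimethyl-1,2,4a,5,6,7,8,8a-octahydronaphthalene-1-carbaldehyde | [O-][N+](=O)c1ccc(cc1)C(=O)O[C@@H]1CC[C@H]2[C@](C)(C=CC[C@]2(C)C=O)[C@H]1CC/C(C)=C/CO[Si](c1ccccc1)(c1ccccc1)C(C)(C)C
F4 | step 12 | (1S,4aS,5R,6R,8aS)-5-[(3E)-5-{[tert-butyl(diphenyl)silyl]oxy}-3-methylpent-3-en-1-yl]-1,4a-dimethyl-6-[(4-nitrobenzoyl)oxy]-1,2,4a,5,6,7,8,8a-octahydronaphthalene-1-carboxylic acid | [O-][N+](=O)c1ccc(cc1)C(=O)O[C@@H]1CC[C@H]2[C@](C)(C=CC[C@]2(C)C(=O)O)[C@H]1CC/C(C)=C/CO[Si](c1ccccc1)(c1ccccc1)C(C)(C)C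
F5 | step 12 | methyl (1S,4aS,5R,6R,8aS)-5-[(3E)-5-{[tert-butyl(diphenyl)silyl]oxy}-3-methylpent-3-en-1-yl]-1,4a-dimethyl-6-[(4-nitrobenzoyl)oxy]-1,2,4a,5,6,7,8,8a-octahydronaphthalene-1-carboxylate | [O-][N+](=O)c1ccc(cc1)C(=O)O[C@@H]1CC[C@H]2[C@](C)(C=CC[C@]2(C)C(=O)OC)[C@H]1CC/C(C)=C/CO[Si](c1ccccc1)(c1ccccc1)C(C)(C)C
F6 | step 12 | methyl (1S,4aS,5R,6R,8aS)-5-[(3E)-5-{[tert-butyl(diphenyl)silyl]oxy}-3-methylpent-3-en-1-yl]-6-hydroxy-1,4a-dimethyl-1,2,4a,5,6,7,8,8a-octahydronaphthalene-1-carboxylate | O[C@@H]1CC[C@H]2[C@](C)(C=CC[C@]2(C)C(=O)OC)[C@H]1CC/C(C)=C/CO[Si](c1ccccc1)(c1ccccc1)C(C)(C)C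
F7 | step 15 | methyl (1S,4aS,5R,8aS)-5-[(3E)-5-hydroxy-3-methylpent-3-en-1-yl]-1,4a-dimethyl-6-oxo-1,2,4a,5,6,7,8,8a-octahydronaphthalene-1-carboxylate | O=C1CC[C@H]2[C@](C)(C=CC[C@]2(C)C(=O)OC)[C@H]1CC/C(C)=C/CO
F8 | step 15 | methyl (1S,4aS,5R,8aS)-5-{2-[(2R,3R)-3-(hydroxymethyl)-2-methyloxiran-2-yl]ethyl}-1,4a-dimethyl-6-oxo-1,2,4a,5,6,7,8,8a-octahydronaphthalene-1-carboxylate | O=C1CC[C@H]2[C@](C)(C=CC[C@]2(C)C(=O)OC)[C@H]1CC[C@@]1(C)O[C@@H]1CO
F9 | step 15 | methyl (1S,4aS,5R,8aS)-5-{2-[(2R,3R)-3-(hydroxymethyl)-2-methyloxiran-2-yl]ethyl}-1,4a-dimethyl-6-oxodecahydronaphthalene-1-carboxylate | O=C1CC[C@H]2[C@](C)(CCC[C@]2(C)C(=O)OC)[C@H]1CC[C@@]1(C)O[C@@H]1CO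
F10 | step 6 | methyl (2E,6R,7S,10E)-12-{[tert-butyl(diphenyl)silyl]oxy}-6-hydroxy-2,10-dimethyl-7-(prop-1-en-2-yl)dodeca-2,10-dienoate | COC(=O)/C(C)=C/CC[C@@H](O)[C@@H](CC/C(C)=C/CO[Si](c1ccccc1)(c1ccccc1)C(C)(C)C)C(C)=C
F11 | step 6 | methyl (2E,6R,7S,10E)-6-acetoxy-12-{[tert-butyl(diphenyl)silyl]oxy}-2,10-dimethyl-7-(prop-1-en-2-yl)dodeca-2,10-dienoate | COC(=O)/C(C)=C/CC[C@@H](OC(C)=O)[C@@H](CC/C(C)=C/CO[Si](c1ccccc1)(c1ccccc1)C(C)(C)C)C(C)=C
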